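**Retrosynthetic overview**
- Target ⇐ BBr3 demethylation ⇐ hydrogenation (stilbene → CH2CH2, aryl ketone → CH2) of a macrocyclic ketone tetramethyl ether.
- Key disconnection: ring B (the 1,4-phenylene) and the 19-membered macrocycle close together by an intramolecular Diels–Alder reaction of a 5-acyl-2-pyrone with an aryl ethynyl ether, followed by loss of CO2.
- Linear precursor ⇐ Negishi acylation (benzylzinc + coumalyl chloride), ethynyl ether from a dichlorovinyl ether, Horner–Wadsworth–Emmons olefination (ring A–CH=CH–ring D), Ullmann etherification (ring C–O–ring D).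
- Building blocks: methyl 3-hydroxy-4,5-dimethoxybenzoate (ring C), 3-hydroxy-4,5-dimethoxybenzaldehyde (ring A), diethyl (3-bromobenzyl)phosphonate (ring D), trichloroethylene plus coumalic acid (the six carbons of ring B).
- Ring order: rings A, C and D are bought as arenes; ring B and the macrocycle form last, in the same step.

Assumption: the target has no stereocentre and is conformationally mobile (achiral), so no enantiocontrol is needed; only the alkene geometries of intermediates are specified.

**Step 1**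
Reactants: 1 methyl 3-hydroxy-4,5-dimethoxybenzoate; 2 diethyl (3-bromobenzyl)phosphonate
Product: 3 methyl 3-[3-(diethoxyphosphorylmethyl)phenoxy]-4,5-dimethoxybenzoate
Conditions: CuI (10 mol %), picolinic acid (20 mol %), K3PO4, DMSO, 90 °C
Reagents that add atoms: none
Why: Ullmann-type Cu(I)-catalysed C–O coupling of the electron-rich phenol with the unactivated aryl bromide runs under a mild phosphate base that leaves the methyl ester and the benzylic phosphonate untouched.

**Step 2**
Reactants: 4 3-hydroxy-4,5-dimethoxybenzaldehyde; 5 trichloroethylene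
Product: 7 3-[(E)-1,2-dichlorovinyloxy]-4,5-dimethoxybenzaldehyde, via dichloroacetylene 6 (not isolated)
Conditions: K2CO3, DMF, 70 °C
Reagents that add atoms: none
Why: Base-induced dehydrochlorination of trichloroethylene gives dichloroacetylene, to which the phenoxide adds anti (nucleophilic addition to a haloalkyne) to give the (E)-dichlorovinyl ether, a base-stable masked ethynyl ether that the non-enolisable aldehyde tolerates.

**Step 3**
Reactants: 3 methyl 3-[3-(diethoxyphosphorylmethyl)phenoxy]-4,5-dimethoxybenzoate; 7 3-[(E)-1,2-dichlorovinyloxy]-4,5-dimethoxybenzaldehyde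
Product: 8 methyl 3-[3-[(E)-2-[3-[(E)-1,2-dichlorovinyloxy]-4,5-dimethoxyphenyl]vinyl]phenoxy]-4,5-dimethoxybenzoate
Conditions: NaH, 15-crown-5 (cat.), THF, 0 °C → rt
Reagents that add atoms: none
Why: Horner–Wadsworth–Emmons olefination of the aryl aldehyde with the benzylic phosphonate anion gives the (E)-stilbene selectively, while the ester reacts far more slowly and the dichlorovinyl ether (H and Cl cis, so no anti-elimination) is left alone.

**Step 4**
Reactants: 8 methyl ester (E)-stilbene from step 3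
Product: 10 [3-[3-[(E)-2-[3-[(E)-1,2-dichlorovinyloxy]-4,5-dimethoxyphenyl]vinyl]phenoxy]-4,5-dimethoxyphenyl]methanol, via aldehyde 9 (not isolated)
Conditions: DIBAL-H (2.5 equiv), CH2Cl2, −78 → 0 °C; Rochelle salt work-up
Reagents that add atoms: none
Why: DIBAL-H hydride reduction takes the methyl ester through the aldehyde to the primary benzylic alcohol without touching the vinyl chlorides, the stilbene or the aryl ethers at low temperature.

**Step 5**
Reactants: 10 dichlorovinyl ether benzylic alcohol from step 4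
Product: 13 [3-[3-[(E)-2-[3-(ethynyloxy)-4,5-dimethoxyphenyl]vinyl]phenoxy]-4,5-dimethoxyphenyl]methanol, via chloroalkynyl ether lithium alkoxide 11 (not isolated), via dilithio alkoxide acetylide 12 (not isolated)
Conditions: n-BuLi (3.3 equiv), THF, −78 → −40 °C; then H2O, −78 °C
Reagents that add atoms: none
Why: In this dichlorovinyl ether route to alkynyl ethers (elimination then halogen–lithium exchange), n-BuLi deprotonates the alcohol and the vinylic C–H, LiCl is lost to give the chloroalkynyl ether, Cl–Li exchange gives the lithium aryloxyacetylide that is protonated on quench, and at −78 °C carbolithiation of the stilbene and ortho-lithiation are slow.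

**Step 6**
Reactants: 13 ethynyl ether benzylic alcohol from step 5
Product: 15 1-(chloromethyl)-3-[3-[(E)-2-[3-(ethynyloxy)-4,5-dimethoxyphenyl]vinyl]phenoxy]-4,5-dimethoxybenzene, via benzylic mesylate 14 (not isolated)
Conditions: MsCl, s-collidine, LiCl, DMF, 0 °C
Reagents that add atoms: lithium chloride, [Li+].[Cl-] (chloride source; the chloride released by methanesulfonyl chloride, CS(=O)(=O)Cl, joins the same pool)
Why: Collington–Meyers chlorination (collidine-buffered mesylation, then SN2 displacement by chloride at the benzylic carbon) avoids free acid, to which the ynol ether would be sensitive.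

**Step 7**
Reactants: 16 coumalic acid (2-oxo-2H-pyran-5-carboxylic acid)
Product: 17 coumalyl chloride (2-oxo-2H-pyran-5-carbonyl chloride)
Conditions: SOCl2 (neat), reflux; evaporate
Reagents that add atoms: thionyl chloride, O=S(Cl)Cl
Why: Acid chloride formation with thionyl chloride is straightforward because the 2-pyrone ring is stable to anhydrous acidic conditions.

**Step 8**
Reactants: 15 benzylic chloride from step 6; 17 coumalyl chloride
Product: 19 5-[2-[3-[3-[(E)-2-[3-(ethynyloxy)-4,5-dimethoxyphenyl]vinyl]phenoxy]-4,5-dimethoxyphenyl]acetyl]-2H-pyran-2-one, via benzylzinc chloride 18 (not isolated)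
Conditions: Zn dust, LiCl, THF, 25 °C; then 17, Pd(PPh3)4 (5 mol %), THF, 0 °C → rt
Reagents that add atoms: none
Why: LiCl-promoted zinc insertion gives a mild benzylzinc reagent, and Pd(0)-catalysed Negishi acylation with the acid chloride is much faster than conjugate addition to the pyrone or deprotonation of the alkyne, so the ketone forms without over-addition.

**Step 9**
Reactants: 19 pyrone ketone ethynyl ether from step 8
Product: 21 macrocyclic (E)-stilbene ketone tetramethyl ether (ring B and the 19-membered ring newly closed; see compound list), via bicyclic lactone cycloadduct 20 (not isolated)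
Conditions: o-xylene (1 mM, slow addition), BHT (cat.), 140 °C
Reagents that add atoms: none
Why: Proposed new method: an inverse-electron-demand intramolecular Diels–Alder reaction in which the nucleophilic terminal carbon of the aryl ynol ether bonds to C6 of the 5-acyl-2-pyrone (β to the ketone, δ to the lactone carbonyl) and the O-bearing carbon bonds to C3, so that the bridged lactone 20 expels CO2 (retro-Diels–Alder) to give a benzene ring with aryloxy and acyl groups para, closing ring B and the macrocycle together under high dilution; the closest known reaction types are the intermolecular para-selective cycloaddition/decarboxylation of coumalate esters with alkoxyalkynes, ynamines and ketene acetals, and intramolecular pyrone Diels–Alder closures of cyclophane rings.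

**Step 10**
Reactants: 21 macrocyclic (E)-stilbene ketone tetramethyl ether
Product: 24 tetra-O-methyl ether of the target, via saturated macrocyclic ketone 22 (not isolated), via macrocyclic benzylic alcohol 23 (not isolated)
Conditions: H2 (4 atm), 10 % Pd/C, EtOAc–AcOH, HClO4 (cat.), 40 °C
Reagents that add atoms: none
Why: Heterogeneous catalytic hydrogenation saturates the stilbene and, with acid, hydrogenolyses the electron-rich 4-aryloxyphenyl ketone via the benzylic alcohol to the methylene group, whereas diaryl and methyl ethers are inert.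

**Step 11**
Reactants: 24 tetra-O-methyl ether of the target
Product: 25 target CNP0511668.0
Conditions: BBr3 (10 equiv), CH2Cl2, −78 °C → rt; then H2O
Reagents that add atoms: none
Why: Lewis-acid ether cleavage with BBr3 (bromide attacks the O-methyl groups of the boron-complexed aryl methyl ethers by SN2) removes all four methyl groups, while the diaryl ether C–O bonds cannot react this way and survive.

**Compound list**
1 | methyl 3-hydroxy-4,5-dimethoxybenzoate | COC(=O)c1cc(O)c(OC)c(OC)c1 | starting material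
2 | diethyl (3-bromobenzyl)phosphonate | CCOP(=O)(Cc1cccc(Br)c1)OCC | starting material
3 | methyl 3-[3-(diethoxyphosphorylmethyl)phenoxy]-4,5-dimethoxybenzoate | COC(=O)c1cc(Oc2cccc(CP(=O)(OCC)OCC)c2)c(OC)c(OC)c1 | intermediate
4 | 3-hydroxy-4,5-dimethoxybenzaldehyde | O=Cc1cc(O)c(OC)c(OC)c1 | starting material
5 | trichloroethylene | ClC=C(Cl)Cl | starting material
6 | dichloroacetylene (not isolated) | ClC#CCl | intermediate
7 | 3-[(E)-1,2-dichlorovinyloxy]-4,5-dimethoxybenzaldehyde | O=Cc1cc(O/C(Cl)=C\Cl)c(OC)c(OC)c1 | intermediate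
8 | methyl 3-[3-[(E)-2-[3-[(E)-1,2-dichlorovinyloxy]-4,5-dimethoxyphenyl]vinyl]phenoxy]-4,5-dimethoxybenzoate | COC(=O)c1cc(Oc2cccc(/C=C/c3cc(O/C(Cl)=C\Cl)c(OC)c(OC)c3)c2)c(OC)c(OC)c1 | intermediate
9 | 3-[3-[(E)-2-[3-[(E)-1,2-dichlorovinyloxy]-4,5-dimethoxyphenyl]vinyl]phenoxy]-4,5-dimethoxybenzaldehyde (not isolated) | O=Cc1cc(Oc2cccc(/C=C/c3cc(O/C(Cl)=C\Cl)c(OC)c(OC)c3)c2)c(OC)c(OC)c1 | intermediate
10 | [3-[3-[(E)-2-[3-[(E)-1,2-dichlorovinyloxy]-4,5-dimethoxyphenyl]vinyl]phenoxy]-4,5-dimethoxyphenyl]methanol | OCc1cc(Oc2cccc(/C=C/c3cc(O/C(Cl)=C\Cl)c(OC)c(OC)c3)c2)c(OC)c(OC)c1 | intermediate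
11 | lithium alkoxide of [3-[3-[(E)-2-[3-(chloroethynyloxy)-4,5-dimethoxyphenyl]vinyl]phenoxy]-4,5-dimethoxyphenyl]methanol (not isolated) | [Li]OCc1cc(Oc2cccc(/C=C/c3cc(OC#CCl)c(OC)c(OC)c3)c2)c(OC)c(OC)c1 | intermediate
12 | dilithio species: lithium benzylic alkoxide bearing the lithium aryloxyacetylide (not isolated) | [Li]OCc1cc(Oc2cccc(/C=C/c3cc(OC#C[Li])c(OC)c(OC)c3)c2)c(OC)c(OC)c1 | intermediate
13 | [3-[3-[(E)-2-[3-(ethynyloxy)-4,5-dimethoxyphenyl]vinyl]phenoxy]-4,5-dimethoxyphenyl]methanol | OCc1cc(Oc2cccc(/C=C/c3cc(OC#C)c(OC)c(OC)c3)c2)c(OC)c(OC)c1 | intermediate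
14 | methanesulfonate of 13 (not isolated) | CS(=O)(=O)OCc1cc(Oc2cccc(/C=C/c3cc(OC#C)c(OC)c(OC)c3)c2)c(OC)c(OC)c1 | intermediate
15 | 1-(chloromethyl)-3-[3-[(E)-2-[3-(ethynyloxy)-4,5-dimethoxyphenyl]vinyl]phenoxy]-4,5-dimethoxybenzene | ClCc1cc(Oc2cccc(/C=C/c3cc(OC#C)c(OC)c(OC)c3)c2)c(OC)c(OC)c1 | intermediate
16 | coumalic acid (2-oxo-2H-pyran-5-carboxylic acid) | O=C(O)C1=COC(=O)C=C1 | starting material
17 | coumalyl chloride (2-oxo-2H-pyran-5-carbonyl chloride) | O=C(Cl)C1=COC(=O)C=C1 | intermediate
18 | benzylzinc chloride derived from 15 (not isolated) | Cl[Zn]Cc1cc(Oc2cccc(/C=C/c3cc(OC#C)c(OC)c(OC)c3)c2)c(OC)c(OC)c1 | intermediate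
19 | 5-[2-[3-[3-[(E)-2-[3-(ethynyloxy)-4,5-dimethoxyphenyl]vinyl]phenoxy]-4,5-dimethoxyphenyl]acetyl]-2H-pyran-2-one | O=C(Cc1cc(Oc2cccc(/C=C/c3cc(OC#C)c(OC)c(OC)c3)c2)c(OC)c(OC)c1)C1=COC(=O)C=C1 | intermediate
20 | macro-bridged 2-oxabicyclo[2.2.2]octa-5,7-dien-3-one cycloadduct: acyl (C(=O)CH2–ring C) on C6, aryloxy (O–ring A) on C8, racemic (not isolated) | COc1cc(/C=C/c2cccc(Oc3cc(CC(=O)C4=CC5C(=O)OC4C=C5O6)cc(OC)c3OC)c2)cc6c1OC | intermediate
21 | macrocyclic ketone: cyclo[–O–(1,4-phenylene, ring B)–C(=O)–CH2–(4,5-dimethoxy-1,3-phenylene, ring C; C-1 to CH2, C-3 to O)–O–(1,3-phenylene, ring D)–(E)-CH=CH–(4,5-dimethoxy-1,3-phenylene, ring A; C-1 to CH, C-3 to O)–] | COc1cc(/C=C/c2cccc(Oc3cc(CC(=O)c4ccc(O5)cc4)cc(OC)c3OC)c2)cc5c1OC | intermediate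
22 | macrocyclic ketone as 21 with CH2CH2 in place of the stilbene CH=CH (not isolated) | COc1cc(CCc2cccc(Oc3cc(CC(=O)c4ccc(O5)cc4)cc(OC)c3OC)c2)cc5c1OC | intermediate
23 | macrocyclic benzylic alcohol as 22 with CH(OH) in place of C=O, racemic (not isolated) | COc1cc(CCc2cccc(Oc3cc(CC(O)c4ccc(O5)cc4)cc(OC)c3OC)c2)cc5c1OC | intermediate
24 | tetra-O-methyl ether of the target: cyclo[–O–(1,4-phenylene)–CH2CH2–(4,5-dimethoxy-1,3-phenylene)–O–(1,3-phenylene)–CH2CH2–(4,5-dimethoxy-1,3-phenylene)–] | COc1cc2cc(c1OC)Oc1ccc(cc1)CCc1cc(OC)c(OC)c(c1)Oc1cccc(c1)CC2 | intermediate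
25 | CNP0511668.0: cyclo[–O–(1,4-phenylene)–CH2CH2–(4,5-dihydroxy-1,3-phenylene)–O–(1,3-phenylene)–CH2CH2–(4,5-dihydroxy-1,3-phenylene)–], achiral | Oc1cc2cc(c1O)Oc1ccc(cc1)CCc1cc(O)c(O)c(c1)Oc1cccc(c1)CC2 | target

**Totals**
Total step count: 11.
Longest linear sequence: 9 steps (1 or 2 → 3 → 8 → 10 → 13 → 15 → 19 → 21 → 24 → 25; the branch from 4 and 5 through 7 is equally long).

**Steps most likely to fail and fallbacks**

Step 9 (macrocyclising pyrone/ynol ether cycloaddition; risks are oligomerisation, thermal loss of the ynol ether, or the wrong regiochemistry). The fallback sets out from 13 and comes back at 24. Ring B is built intermolecularly and the macrocycle is closed at carbon instead. Alcohol 13 is heated with commercial methyl coumalate (toluene, 110 °C, 0.5 M). The racemic bicyclic lactone adduct methyl 8-aryloxy-3-oxo-2-oxabicyclo[2.2.2]octa-5,7-diene-6-carboxylate F1 loses CO2 in the flask and gives the methyl 4-aryloxybenzoate benzylic alcohol F2. DIBAL-H reduces the ester to the bis(benzylic) diol F3, and MnO2 oxidises both alcohols to the dialdehyde F4. Intramolecular McMurry coupling (TiCl4, Zn, pyridine, THF, reflux, high dilution) gives the macrocyclic bis-stilbene F5 (E/Z mixture at the new alkene). Hydrogenation (H2, Pd/C, EtOAc) of both alkenes gives 24.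

Step 8 (benzylzinc formation and acylation with a pyrone acid chloride while a terminal ynol ether is present). The fallback sets out from 15 and comes back at 19. The polarity is reversed. Commercial 5-bromo-2H-pyran-2-one is stannylated (hexabutylditin, Pd(PPh3)4, dioxane, 80 °C) to 5-(tributylstannyl)-2H-pyran-2-one F6. Benzylic chloride 15 is then joined to F6 under CO (1 atm) with PdCl2(PPh3)2 in THF at 50 °C (carbonylative Stille coupling; the ketone carbon comes from CO), which gives 19 directly.

Step 6 (chlorination with the terminal ynol ether exposed to electrophilic reagents). The fallback sets out from 10 and comes back at 19. The alkyne is carried through as its C-silyl derivative. The dilithio species 12, generated from 10 as in step 5, is quenched with Me3SiCl to give the O,C-bis(trimethylsilyl) compound F7. Aqueous citric acid work-up hydrolyses only the silyl ether and leaves the C-trimethylsilyl ynol ether alcohol F8. Chlorination as in step 6 passes through the mesylate F9 to the benzylic chloride F10. Zinc insertion gives the benzylzinc chloride F11, and Pd-catalysed acylation with 17 as in step 8 gives the silylated pyrone ketone F12. Bu4NF buffered with AcOH (THF, −20 °C) removes the silyl group and gives 19.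

**Further compounds**
F1 | step 9 | methyl 8-aryloxy-3-oxo-2-oxabicyclo[2.2.2]octa-5,7-diene-6-carboxylate, aryl = ring A unit of 13, racemic, formed in the flask | COC(=O)C1=CC2C(=O)OC1C=C2Oc3cc(/C=C/c4cccc(Oc5cc(CO)cc(OC)c5OC)c4)cc(OC)c3OC
F2 | step 9 | methyl 4-[5-[(E)-2-[3-[5-(hydroxymethyl)-2,3-dimethoxyphenoxy]phenyl]vinyl]-2,3-dimethoxyphenoxy]benzoate | COC(=O)c1ccc(Oc2cc(/C=C/c3cccc(Oc4cc(CO)cc(OC)c4OC)c3)cc(OC)c2OC)cc1
F3 | step 9 | diol: [4-[5-[(E)-2-[3-[5-(hydroxymethyl)-2,3-dimethoxyphenoxy]phenyl]vinyl]-2,3-dimethoxyphenoxy]phenyl]methanol | OCc1ccc(Oc2cc(/C=C/c3cccc(Oc4cc(CO)cc(OC)c4OC)c3)cc(OC)c2OC)cc1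
F4 | step 9 | dialdehyde: 4-[5-[(E)-2-[3-(5-formyl-2,3-dimethoxyphenoxy)phenyl]vinyl]-2,3-dimethoxyphenoxy]benzaldehyde | O=Cc1ccc(Oc2cc(/C=C/c3cccc(Oc4cc(C=O)cc(OC)c4OC)c3)cc(OC)c2OC)cc1
F5 | step 9 | macrocyclic bis-stilbene: 24 with both CH2CH2 bridges as CH=CH (ring A–ring D alkene E, ring B–ring C alkene E/Z mixture) | COc1cc(/C=C/c2cccc(Oc3cc(C=Cc4ccc(O5)cc4)cc(OC)c3OC)c2)cc5c1OC
F6 | step 8 | 5-(tributylstannyl)-2H-pyran-2-one | CCCC[Sn](CCCC)(CCCC)C1=COC(=O)C=C1
F7 | step 6 | O,C-bis(trimethylsilyl) derivative of 13 (trimethylsilyl ether, trimethylsilyl-capped ynol ether), formed in the flask | C[Si](C)(C)OCc1cc(Oc2cccc(/C=C/c3cc(OC#C[Si](C)(C)C)c(OC)c(OC)c3)c2)c(OC)c(OC)c1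
F8 | step 6 | [3-[3-[(E)-2-[4,5-dimethoxy-3-[(trimethylsilyl)ethynyloxy]phenyl]vinyl]phenoxy]-4,5-dimethoxyphenyl]methanol | OCc1cc(Oc2cccc(/C=C/c3cc(OC#C[Si](C)(C)C)c(OC)c(OC)c3)c2)c(OC)c(OC)c1
F9 | step 6 | methanesulfonate of F8, formed in the flask | CS(=O)(=O)OCc1cc(Oc2cccc(/C=C/c3cc(OC#C[Si](C)(C)C)c(OC)c(OC)c3)c2)c(OC)c(OC)c1
F10 | step 6 | benzylic chloride corresponding to F8 | ClCc1cc(Oc2cccc(/C=C/c3cc(OC#C[Si](C)(C)C)c(OC)c(OC)c3)c2)c(OC)c(OC)c1
F11 | step 6 | benzylzinc chloride from F10, formed in the flask | Cl[Zn]Cc1cc(Oc2cccc(/C=C/c3cc(OC#C[Si](C)(C)C)c(OC)c(OC)c3)c2)c(OC)c(OC)c1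
F12 | step 6 | C-trimethylsilyl derivative of 19 | O=C(Cc1cc(Oc2cccc(/C=C/c3cc(OC#C[Si](C)(C)C)c(OC)c(OC)c3)c2)c(OC)c(OC)c1)C1=COC(=O)C=C1
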